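**Retrosynthetic overview**
1. Target ⇒ seco-aldehyde 20 by cutting C9–C10: a ring-closing Mukaiyama aldol of the furanone (as its 3-silyloxyfuran) onto the C9 aldehyde is the last step, closes the oxa-bridged nine-membered ring and sets C9 and C10 together.
2. 20 ⇒ cis-lactone 14 (acetonide off, O9 silylated, O8 methacryloylated, C9 oxidised); the methacrylate and the methylene lactone are in place before ring closure.
3. 14 ⇒ Z-enal 8 + allylic bromide 12 by indium Barbier allylation/lactonisation (C6–C7 bond; C6 and C7 set, C8 from the chiral pool).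
4. 8 ⇒ (Z)-3-methylpent-2-en-4-yn-1-ol + (S)-2-acetoxypropanoyl chloride (acyl Sonogashira, oxa-Michael closure); 12 ⇒ (R)-glyceraldehyde acetonide + methyl acrylate.
5. Ring order: 3(2H)-furanone first, γ-lactone second, ten-membered carbocycle last.

Convention: germacrane numbering is used (C1 furanone C=O, C2 =CH, C3 enol-ether carbon, C4(CH3)=C5, C6 lactone carbinol, C7, C8 ester carbinol, C9 carbinol, C10 quaternary, C11–C13 methylene lactone); the target as drawn is 4Z,6S,7S,8S,9R,10R with a cis-fused lactone; building blocks that end up in the target are numbered as reactants.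
Assumption: the furanone C10–H centre in 4–20 is drawn S as introduced from 3; it is configurationally labile and irrelevant, because step 13 planarises and resets it.

**Step 1**
Reactants: 1 (Z)-3-methylpent-2-en-4-yn-1-ol
Product: 2 tert-butyldimethyl{[(2Z)-3-methylpent-2-en-4-yn-1-yl]oxy}silane
Conditions: TBSCl, imidazole, CH2Cl2, 0 °C → rt
Reagents that add atoms: tert-butyldimethylsilyl chloride, CC(C)(C)[Si](C)(C)Cl
Why: Silyl ether formation masks the C6 hydroxyl, which would otherwise add to the ynone and furanone built next; no stereocentre is formed and the Z-alkene is untouched.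

**Step 2**
Reactants: 2 tert-butyldimethyl{[(2Z)-3-methylpent-2-en-4-yn-1-yl]oxy}silane; 3 (2S)-2-(acetyloxy)propanoyl chloride
Product: 4 (2S,6Z)-8-[(tert-butyldimethylsilyl)oxy]-6-methyl-3-oxooct-6-en-4-yn-2-yl acetate
Conditions: PdCl2(PPh3)2 (2 mol %), CuI (4 mol %), Et3N (1.3 equiv), THF, rt
Reagents that add atoms: none
Why: Acyl Sonogashira coupling of the terminal alkyne with the acid chloride gives the ynone (C1–C3 unit) directly, and the lactate centre it carries (C10) is only a placeholder.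

**Step 3**
Reactants: 4 (2S,6Z)-8-[(tert-butyldimethylsilyl)oxy]-6-methyl-3-oxooct-6-en-4-yn-2-yl acetate
Product: 6 (2S)-5-{(2Z)-4-[(tert-butyldimethylsilyl)oxy]but-2-en-2-yl}-2-methylfuran-3(2H)-one, via hydroxy ynone 5 (not isolated)
Conditions: K2CO3 (0.3 equiv), MeOH, 0 °C → rt
Reagents that add atoms: none
Why: Methanolysis of the activated α-keto acetate (transesterification) frees the C10 hydroxyl, which closes onto the ynone β-carbon C3 by 5-endo-dig oxa-Michael addition to give the 3(2H)-furanone.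

**Step 4**
Reactants: 6 (2S)-5-{(2Z)-4-[(tert-butyldimethylsilyl)oxy]but-2-en-2-yl}-2-methylfuran-3(2H)-one
Product: 7 (2S)-5-[(2Z)-4-hydroxybut-2-en-2-yl]-2-methylfuran-3(2H)-one
Conditions: HF·pyridine, pyridine, THF, 0 °C
Reagents that add atoms: none
Why: Buffered fluoride desilylation frees the primary allylic alcohol without the strong acid or base that could trigger oxa-Michael addition of this Z-positioned hydroxyl to the furanone.

**Step 5**
Reactants: 7 (2S)-5-[(2Z)-4-hydroxybut-2-en-2-yl]-2-methylfuran-3(2H)-one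
Product: 8 (2Z)-3-[(5S)-5-methyl-4-oxo-4,5-dihydrofuran-2-yl]but-2-enal
Conditions: MnO2 (15 equiv), CH2Cl2, rt, dark
Reagents that add atoms: none
Why: Neutral heterogeneous MnO2 oxidation of the allylic alcohol gives the Z-enal without Z/E isomerisation and without touching the enolisable furanone.

**Step 6**
Reactants: 9 (4R)-2,2-dimethyl-1,3-dioxolane-4-carbaldehyde; 10 methyl acrylate
Product: 11 methyl 2-{[(4R)-2,2-dimethyl-1,3-dioxolan-4-yl](hydroxy)methyl}prop-2-enoate (both carbinol epimers)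
Conditions: DABCO (0.5 equiv), neat methyl acrylate (3 equiv), rt, 5 d
Reagents that add atoms: none
Why: The Morita–Baylis–Hillman reaction joins C7 to C11; the C8 stereocentre comes unchanged from the chiral pool and the new carbinol centre is destroyed in step 7.

**Step 7**
Reactants: 11 methyl 2-{[(4R)-2,2-dimethyl-1,3-dioxolan-4-yl](hydroxy)methyl}prop-2-enoate
Product: 12 methyl (2Z)-2-(bromomethyl)-3-[(4S)-2,2-dimethyl-1,3-dioxolan-4-yl]prop-2-enoate
Conditions: NBS, Me2S, CH2Cl2, 0 °C → rt
Reagents that add atoms: N-bromosuccinimide, O=C1CCC(=O)N1Br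
Why: Corey–Kim-type activation of the hydroxyl as an alkoxysulfonium salt followed by SN2' attack of bromide converts both epimers into the thermodynamically preferred (Z)-2-(bromomethyl)enoate, with the dioxolanyl group cis to CH2Br.

**Step 8**
Reactants: 8 (2Z)-3-[(5S)-5-methyl-4-oxo-4,5-dihydrofuran-2-yl]but-2-enal; 12 methyl (2Z)-2-(bromomethyl)-3-[(4S)-2,2-dimethyl-1,3-dioxolan-4-yl]prop-2-enoate
Product: 14 (4S,5S)-4-[(4S)-2,2-dimethyl-1,3-dioxolan-4-yl]-3-methylidene-5-{(1Z)-2-[(5S)-5-methyl-4-oxo-4,5-dihydrofuran-2-yl]prop-1-en-1-yl}oxolan-2-one, via hydroxy ester 13 (not isolated)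
Conditions: indium powder (1.5 equiv), THF/H2O (3:1), rt; then PPTS (10 mol %), CH2Cl2, rt
Reagents that add atoms: none
Why: Indium Barbier allylation through a closed chair transition state with the dioxolanyl group axial gives the C6/C7 syn adduct, the aldehyde attacking the allyl face anti to the C8–C9 bond (C8–H in the alkene plane to avoid allylic 1,3-strain, C8–O outside), which sets 6S and 7S, and acid-catalysed lactonisation then gives the cis-fused α-methylene-γ-butyrolactone.

**Step 9**
Reactants: 14 the cis-lactone acetonide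
Product: 15 (4R,5S)-4-[(1S)-1,2-dihydroxyethyl]-3-methylidene-5-{(1Z)-2-[(5S)-5-methyl-4-oxo-4,5-dihydrofuran-2-yl]prop-1-en-1-yl}oxolan-2-one
Conditions: AcOH/H2O (4:1), 40 °C
Reagents that add atoms: none
Why: Acid-catalysed acetal hydrolysis removes the acetonide, and aqueous acetic acid is too weak to open or translactonise the γ-lactone.

**Step 10**
Reactants: 15 the lactone diol; 16 methacrylic anhydride
Product: 18 (1S)-1-[(2S,3S)-4-methylidene-2-{(1Z)-2-[(5S)-5-methyl-4-oxo-4,5-dihydrofuran-2-yl]prop-1-en-1-yl}-5-oxooxolan-3-yl]-2-[(triethylsilyl)oxy]ethyl 2-methylprop-2-enoate, via mono-TES ether 17 (not isolated)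
Conditions: TESCl (1.05 equiv), imidazole, CH2Cl2, −40 °C; then methacrylic anhydride, pyridine, DMAP (10 mol %), 0 °C → rt
Reagents that add atoms: chlorotriethylsilane, CC[Si](CC)(CC)Cl
Why: Sterically controlled silylation takes the primary C9 hydroxyl and DMAP-catalysed (Steglich-type) acylation then esterifies the remaining C8 hydroxyl, pyridine being too weak a base to O-acylate the furanone enol.

**Step 11**
Reactants: 18 the O8-methacrylate O9-TES ether
Product: 19 (1S)-2-hydroxy-1-[(2S,3S)-4-methylidene-2-{(1Z)-2-[(5S)-5-methyl-4-oxo-4,5-dihydrofuran-2-yl]prop-1-en-1-yl}-5-oxooxolan-3-yl]ethyl 2-methylprop-2-enoate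
Conditions: HF·pyridine, pyridine, THF, 0 °C
Reagents that add atoms: none
Why: Buffered fluoride desilylation frees the primary alcohol under slightly acidic conditions, where 1,2-acyl migration of the methacrylate from O8 to O9 is slow.

**Step 12**
Reactants: 19 the hydroxy methacrylate
Product: 20 (1S)-1-[(2S,3S)-4-methylidene-2-{(1Z)-2-[(5S)-5-methyl-4-oxo-4,5-dihydrofuran-2-yl]prop-1-en-1-yl}-5-oxooxolan-3-yl]-2-oxoethyl 2-methylprop-2-enoate
Conditions: Dess–Martin periodinane (1.3 equiv), CH2Cl2, 0 °C → rt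
Reagents that add atoms: none
Why: Dess–Martin oxidation gives the α-acyloxy aldehyde under non-basic conditions, so the C8 stereocentre is not epimerised.

**Step 13**
Reactants: 20 the seco-aldehyde
Product: 23 the target (4Z,6S,7S,8S,9R,10R)-9-hydroxy-1-oxo-3,10-epoxygermacra-2,4,11(13)-trien-12,6-olid-8-yl 2-methylprop-2-enoate, via silyloxyfuran 21 (not isolated), via trimethylsilyl ether 22 (not isolated)
Conditions: i-Pr2NEt (1.3 equiv), TMSOTf (1.6 equiv), CH2Cl2 (1 mM), −78 → −40 °C; then 0.5 M aq. citric acid, THF, 0 °C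
Reagents that add atoms: none
Why: Proposed new method: ring-closing Mukaiyama aldol in which the furanone is soft-enolised to its aromatic 3-silyloxyfuran and C10 (furan C2, its most nucleophilic position) attacks the TMSOTf-activated C9 aldehyde, closing the oxa-bridged nine-membered ring with silyl transfer to O9; the closest known reactions are intermolecular C2-aldol additions of 2-alkyl-3-silyloxyfurans to aldehydes, one-pot TMSOTf/amine enol-silane formation–Mukaiyama additions and aldol macrocyclisations; stereocontrol is by the short tether, which holds C7 gauche to the forming bond so that the C8–O ester dipole lies anti to the aldehyde C=O (Cornforth arrangement, silylated O9 away from the ester) and gives the 8,9-syn carbinol (9R), while the antiperiplanar open transition state, the only one keeping O9 away from both the furan face and the C1–OSiMe3 group, places the C9 oxygen and the C10 methyl syn, which means 10R.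

**Compound list**
1 | (Z)-3-methylpent-2-en-4-yn-1-ol | C#C/C(C)=C\CO | starting material
2 | tert-butyldimethyl{[(2Z)-3-methylpent-2-en-4-yn-1-yl]oxy}silane | C#C/C(C)=C\CO[Si](C)(C)C(C)(C)C | intermediate
3 | (2S)-2-(acetyloxy)propanoyl chloride | CC(=O)O[C@@H](C)C(=O)Cl | starting material
4 | (2S,6Z)-8-[(tert-butyldimethylsilyl)oxy]-6-methyl-3-oxooct-6-en-4-yn-2-yl acetate | CC(=O)O[C@@H](C)C(=O)C#C/C(C)=C\CO[Si](C)(C)C(C)(C)C | intermediate
5 | (2S,6Z)-8-[(tert-butyldimethylsilyl)oxy]-2-hydroxy-6-methyloct-6-en-4-yn-3-one | C[C@H](O)C(=O)C#C/C(C)=C\CO[Si](C)(C)C(C)(C)C | intermediate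
6 | (2S)-5-{(2Z)-4-[(tert-butyldimethylsilyl)oxy]but-2-en-2-yl}-2-methylfuran-3(2H)-one | C[C@@H]1OC(=CC1=O)/C(C)=C\CO[Si](C)(C)C(C)(C)C | intermediate
7 | (2S)-5-[(2Z)-4-hydroxybut-2-en-2-yl]-2-methylfuran-3(2H)-one | C[C@@H]1OC(=CC1=O)/C(C)=C\CO | intermediate
8 | (2Z)-3-[(5S)-5-methyl-4-oxo-4,5-dihydrofuran-2-yl]but-2-enal | C[C@@H]1OC(=CC1=O)/C(C)=C\C=O | intermediate
9 | (4R)-2,2-dimethyl-1,3-dioxolane-4-carbaldehyde | CC1(C)OC[C@H](C=O)O1 | starting material
10 | methyl acrylate | C=CC(=O)OC | starting material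
11 | methyl 2-{[(4R)-2,2-dimethyl-1,3-dioxolan-4-yl](hydroxy)methyl}prop-2-enoate (both carbinol epimers) | C=C(C(=O)OC)C(O)[C@H]1COC(C)(C)O1 | intermediate
12 | methyl (2Z)-2-(bromomethyl)-3-[(4S)-2,2-dimethyl-1,3-dioxolan-4-yl]prop-2-enoate | BrC/C(C(=O)OC)=C\[C@H]1COC(C)(C)O1 | intermediate
13 | methyl (3S,4S,5Z)-3-[(4S)-2,2-dimethyl-1,3-dioxolan-4-yl]-4-hydroxy-2-methylidene-6-[(5S)-5-methyl-4-oxo-4,5-dihydrofuran-2-yl]hept-5-enoate | CC1(C)OC[C@@H](O1)[C@@H](C(=C)C(=O)OC)[C@@H](O)/C=C(/C)C2=CC(=O)[C@H](C)O2 | intermediate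
14 | (4S,5S)-4-[(4S)-2,2-dimethyl-1,3-dioxolan-4-yl]-3-methylidene-5-{(1Z)-2-[(5S)-5-methyl-4-oxo-4,5-dihydrofuran-2-yl]prop-1-en-1-yl}oxolan-2-one | CC1(C)OC[C@@H](O1)[C@H]2C(=C)C(=O)O[C@H]2/C=C(/C)C2=CC(=O)[C@H](C)O2 | intermediate
15 | (4R,5S)-4-[(1S)-1,2-dihydroxyethyl]-3-methylidene-5-{(1Z)-2-[(5S)-5-methyl-4-oxo-4,5-dihydrofuran-2-yl]prop-1-en-1-yl}oxolan-2-one | O[C@H](CO)[C@H]1C(=C)C(=O)O[C@H]1/C=C(/C)C1=CC(=O)[C@H](C)O1 | intermediate
16 | methacrylic anhydride | C=C(C)C(=O)OC(=O)C(C)=C | starting material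
17 | (4R,5S)-4-{(1S)-1-hydroxy-2-[(triethylsilyl)oxy]ethyl}-3-methylidene-5-{(1Z)-2-[(5S)-5-methyl-4-oxo-4,5-dihydrofuran-2-yl]prop-1-en-1-yl}oxolan-2-one | O[C@H](CO[Si](CC)(CC)CC)[C@H]1C(=C)C(=O)O[C@H]1/C=C(/C)C1=CC(=O)[C@H](C)O1 | intermediate
18 | (1S)-1-[(2S,3S)-4-methylidene-2-{(1Z)-2-[(5S)-5-methyl-4-oxo-4,5-dihydrofuran-2-yl]prop-1-en-1-yl}-5-oxooxolan-3-yl]-2-[(triethylsilyl)oxy]ethyl 2-methylprop-2-enoate | C=C(C)C(=O)O[C@H](CO[Si](CC)(CC)CC)[C@H]1C(=C)C(=O)O[C@H]1/C=C(/C)C1=CC(=O)[C@H](C)O1 | intermediate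
19 | (1S)-2-hydroxy-1-[(2S,3S)-4-methylidene-2-{(1Z)-2-[(5S)-5-methyl-4-oxo-4,5-dihydrofuran-2-yl]prop-1-en-1-yl}-5-oxooxolan-3-yl]ethyl 2-methylprop-2-enoate | C=C(C)C(=O)O[C@H](CO)[C@H]1C(=C)C(=O)O[C@H]1/C=C(/C)C1=CC(=O)[C@H](C)O1 | intermediate
20 | (1S)-1-[(2S,3S)-4-methylidene-2-{(1Z)-2-[(5S)-5-methyl-4-oxo-4,5-dihydrofuran-2-yl]prop-1-en-1-yl}-5-oxooxolan-3-yl]-2-oxoethyl 2-methylprop-2-enoate | C=C(C)C(=O)O[C@H](C=O)[C@H]1C(=C)C(=O)O[C@H]1/C=C(/C)C1=CC(=O)[C@H](C)O1 | intermediate
21 | (1S)-1-[(2S,3S)-4-methylidene-2-{(1Z)-2-[5-methyl-4-(trimethylsilyloxy)furan-2-yl]prop-1-en-1-yl}-5-oxooxolan-3-yl]-2-oxoethyl 2-methylprop-2-enoate | C=C(C)C(=O)O[C@H](C=O)[C@H]1C(=C)C(=O)O[C@H]1/C=C(/C)c1cc(O[Si](C)(C)C)c(C)o1 | intermediate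
22 | 9-O-trimethylsilyl ether of the target, (4Z,6S,7S,8S,9R,10R)-1-oxo-9-(trimethylsilyloxy)-3,10-epoxygermacra-2,4,11(13)-trien-12,6-olid-8-yl 2-methylprop-2-enoate | C=C(C)C(=O)O[C@H]1[C@H]2C(=C)C(=O)O[C@H]2/C=C(/C)C2=CC(=O)[C@](C)(O2)[C@@H]1O[Si](C)(C)C | intermediate
23 | CNP0252578.4, (4Z,6S,7S,8S,9R,10R)-9-hydroxy-1-oxo-3,10-epoxygermacra-2,4,11(13)-trien-12,6-olid-8-yl 2-methylprop-2-enoate (3(2H)-furanone bridging C3/C10, cis-fused α-methylene-γ-lactone at C6/C7) | C=C(C)C(=O)O[C@H]1[C@H]2C(=C)C(=O)O[C@H]2/C=C(/C)C2=CC(=O)[C@](C)(O2)[C@@H]1O | target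

**Totals**
Total step count: 13. Longest linear sequence: 11 steps (steps 1–5 and 8–13, from 1); the branch from 9 (steps 6 and 7) joins at step 8.

**Three steps most likely to fail**

Step 13 (ring-closing aldol). The risks are no cyclisation, enolisation of the α-acyloxy aldehyde, or the wrong C9/C10 pair. Fallback: set out from 20, form 21 at −78 °C with only one equivalent of TMSOTf and quench it with NBS to obtain the C10 bromide of the seco-aldehyde F1 (both C10 epimers, which converge). Treat it with SmI2 (divalent samarium, 2.2 equiv) in THF at −78 °C under high dilution. A trivalent samarium enolate is then generated reductively and regiospecifically at C10, without base or Lewis acid, and adds to the C9 aldehyde through a chelated closed six-membered transition state (Reformatsky-type aldol cyclisation, a reaction class established for strained medium rings). The ring-locked enolate geometry (methyl cis to the enolate oxygen) again gives the C9–OH/C10–CH3 syn pair. Aqueous work-up gives 23, where the fallback rejoins the route.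

Step 8 (Barbier allylation). The risks are insufficient facial control by the dioxolane, or side reactions of the free C6 hydroxyl with the furanone before lactonisation. Fallback: set out from 11 and acetylate it (Ac2O, DMAP, pyridine) to the Morita–Baylis–Hillman acetate F2. Copper-catalysed SN2' borylation (B2pin2, CuCl 10 mol %, KOAc, DMF, rt) then gives the 2-(methoxycarbonyl)allyl pinacolboronate F3, with the dioxolanyl group cis to CH2B. Allylboration of 8 with this boronate, catalysed by the chiral phosphoric acid (R)-TRIP (toluene, −30 °C → rt), runs through a closed chair transition state that enforces the syn relation, while the catalyst rather than the dioxolane selects the aldehyde face. The O-boryl hydroxy ester lactonises (PPTS) to 14, where the fallback rejoins the route.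

Step 11 (unmasking the C9 alcohol). The risk is 1,2-acyl migration of the methacrylate from O8 to the freed primary O9 in 19. Fallback: set out from 18 and go directly to 20 by Swern oxidation ((COCl)2, DMSO, CH2Cl2, −78 → −30 °C, then Et3N). Under these conditions a primary triethylsilyl ether is cleaved by the chlorosulfonium species and oxidised in the same flask, so 19 never exists. This detour makes no new compound (F0) and rejoins the route at 20.

**Further compounds**
F1 | step 13 | (1S)-1-[(2S,3S)-2-{(1Z)-2-(5-bromo-5-methyl-4-oxo-4,5-dihydrofuran-2-yl)prop-1-en-1-yl}-4-methylidene-5-oxooxolan-3-yl]-2-oxoethyl 2-methylprop-2-enoate (both C10 epimers) | C=C(C)C(=O)O[C@H](C=O)[C@H]1C(=C)C(=O)O[C@H]1/C=C(/C)C1=CC(=O)C(C)(Br)O1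
F2 | step 8 | methyl 2-{(acetyloxy)[(4R)-2,2-dimethyl-1,3-dioxolan-4-yl]methyl}prop-2-enoate (both epimers at the acetoxy carbon) | C=C(C(=O)OC)C(OC(C)=O)[C@H]1COC(C)(C)O1
F3 | step 8 | methyl (2E)-3-[(4S)-2,2-dimethyl-1,3-dioxolan-4-yl]-2-[(4,4,5,5-tetramethyl-1,3,2-dioxaborolan-2-yl)methyl]prop-2-enoate | COC(=O)/C(CB1OC(C)(C)C(C)(C)O1)=C/[C@H]1COC(C)(C)O1
F0 | step 11 | none | none
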